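**Plan**

Numbering: tetrahydrofuran O1, C2(Ar), C3, C4, C5(Ar), with C3′ and C4′ as the exocyclic CH2 carbons. The target is the 2,3-trans/3,4-cis/4,5-trans isomer, a meso compound whose mirror plane contains O1 and bisects C3–C4.
Cuts: the four phenol protecting groups and the two acetates come off first. C3′ and C4′ are then tied back into a cis-fused γ-lactone, and the tetrahydrofuran ring is cut at O1–C2 and C3–C4.
Enabling feature: in the ring, O1–C5(Ar)–C4 bearing C4′ is a masked aryl vinyl oxirane (benzylic oxygen next to an allylic carbon). C2(Ar)–C3 bearing C3′ is a masked arylidene 1,3-dicarbonyl acceptor, so the ring is an O–C–C dipole plus a two-carbon acceptor, both made from one aldehyde.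
Forward: ylide epoxidation and Knoevenagel condensation give the two halves, and Pd(0) joins them and closes the tetrahydrofuran (ring 1). Vinyl cleavage and reduction close a temporary lactone (ring 2), which hydride reopens; acetylation and hydrogenolysis finish the route.
Stereochemistry: C5 and C4 come from the trans-oxirane (net retention at C4). C2 comes from reversible alkoxide addition before the irreversible closure (2,5-cis), and C3 from the cis fusion of the lactone. The racemic series merges into an achiral diol.

Key step: step 4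

Remark: the descriptors (2R,3S,4R,5S) describe a meso, achiral molecule, so no absolute control is needed. Chiral intermediates are racemic, and their SMILES show one enantiomer only to convey relative configuration.

**Step 1**
Reactants: 1 tetrahydrothiophene; 2 allyl bromide
Product: 3 1-allyltetrahydrothiophenium bromide
Conditions: MeOH–H2O (9:1), rt; evaporate, triturate with Et2O
Reagents that add atoms: none
Why: SN2 S-alkylation of a soft dialkyl sulfide by a reactive allylic bromide is a standard entry to crystalline sulfonium salts and creates no stereocentre.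

**Step 2**
Reactants: 3 1-allyltetrahydrothiophenium bromide; 4 3,4-bis(benzyloxy)benzaldehyde
Product: 6 (±)-trans-2-[3,4-bis(benzyloxy)phenyl]-3-vinyloxirane, via allyl sulfonium ylide 5 (not isolated)
Conditions: powdered KOH, MeCN, 0 °C → rt; chromatography on Et3N-deactivated silica
Reagents that add atoms: none
Why: In this Johnson–Corey–Chaykovsky epoxidation the semi-stabilised allylide attacks the aldehyde through its α-carbon, and under lithium-free aprotic conditions betaine formation is partly reversible, so the faster-closing anti betaine should dominate and give mainly the trans-oxirane, the cis isomer being removed on base-washed silica.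

**Step 3**
Reactants: 4 3,4-bis(benzyloxy)benzaldehyde; 7 Meldrum's acid
Product: 8 5-[3,4-bis(benzyloxy)benzylidene]-2,2-dimethyl-1,3-dioxane-4,6-dione
Conditions: piperidinium acetate (10 mol %), toluene, 4 Å MS, rt; recrystallise
Reagents that add atoms: none
Why: Knoevenagel condensation of the strongly CH-acidic Meldrum's acid with a non-enolisable aromatic aldehyde is routine, the electron-rich arylidene resists a second addition, and the symmetric dicarbonyl removes any alkene-geometry issue.

**Step 4**
Reactants: 6 (±)-trans-2-[3,4-bis(benzyloxy)phenyl]-3-vinyloxirane; 8 5-[3,4-bis(benzyloxy)benzylidene]-2,2-dimethyl-1,3-dioxane-4,6-dione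
Product: 9 (±)-1,3-bis[3,4-bis(benzyloxy)phenyl]-8,8-dimethyl-4-vinyl-2,7,9-trioxaspiro[4.5]decane-6,10-dione (spiro-Meldrum tetrahydrofuran; 2,5-cis-diaryl; 4,5-trans)
Conditions: Pd2(dba)3·CHCl3 (2.5 mol %), dppe (6 mol %), THF, 0 °C → rt, slow addition of 6 to 8 and catalyst
Reagents that add atoms: none
Why: Pd(0) ionises the allylic C4–O bond of 6 from the face opposite oxygen, the freed benzylic alkoxide adds to the arylidene carbon of 8 (O1–C2), and the Meldrum carbanion thus unveiled attacks the near allyl terminus opposite palladium (C3–C4). The closest known reaction type is the palladium-catalysed formal (3+2) annulation of vinyl oxiranes with doubly activated alkenes such as arylidene malononitriles and alkylidene Meldrum's acids, used here with an oxirane that carries an aryl group on its second ring carbon. The tetrahydrofuran closes in the 5-exo mode on the π-allyl unit, because the three-atom C2–O1–C5 tether places the carbanion within reach of C4, whereas attack at the terminal CH2 would need a 7-endo closure. C4 is controlled by the oxirane geometry through two inversions (net retention, trans-oxirane to 4,5-trans ring), and should the allyl faces exchange by π–σ–π motion through the unsubstituted terminus, the closure that turns the C5 aryl group away from the allyl–palladium fragment leads to the same 4,5-trans relation. C2 is controlled by the reversibility of the oxa-Michael addition to this very electrophilic acceptor, so the irreversible C–C closure can select the envelope in which both aryl groups next to O1 sit pseudo-equatorially (2,5-cis), while spiro C3 with its two identical carbonyl arms is not yet stereogenic. The step needs capture of the alkoxide to outrun hydride shift to an aryl ketone and oligomerisation, which the high electrophilicity of 8, its excess during the slow addition of 6 and a halide-free chelating phosphine catalyst should secure.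

**Step 5**
Reactants: 9 spiro-Meldrum tetrahydrofuran
Product: 13 (±)-cis-fused 4,6-bis[3,4-bis(benzyloxy)phenyl]-3-oxotetrahydro-1H,3H-furo[3,4-c]furan-3a-carboxylic acid (both aryl groups exo), via secondary ozonide 10 (not isolated), via C4-formyl spiro adduct 11 (not isolated), via C4-hydroxymethyl spiro adduct 12 (not isolated)
Conditions: O3, CH2Cl2, −78 °C (Sudan III end point); PPh3, −78 °C → rt; evaporate; NaBH4, THF–i-PrOH, 0 °C; 10% citric acid, acid–base extraction
Reagents that add atoms: ozone [O-][O+]=O
Why: Ozonolysis (Criegee sequence, phosphine work-up) stopped at the dye end point should cleave only the monosubstituted alkene, borohydride then reduces the hindered aldehyde, and the C4′ alkoxide acylates itself on the one Meldrum carbonyl lying on its own ring face with loss of acetone, which makes C3 stereogenic with C3′ cis to C4′; ozone is preferred to an osmium-based cleavage because a transient vicinal diol could lactonise through its secondary hydroxyl and trap the surplus carbon.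

**Step 6**
Reactants: 13 lactone acid
Product: 14 (±)-cis-fused 4,6-bis[3,4-bis(benzyloxy)phenyl]tetrahydro-1H,3H-furo[3,4-c]furan-1-one (both aryl groups exo)
Conditions: DMSO, 120 °C, N2
Reagents that add atoms: none
Why: Malonic-type thermal decarboxylation through the six-membered cyclic transition state gives the lactone enol, and its C-protonation can only furnish the cis-fused bicyclo[3.3.0] system, so H-3 ends up cis to H-4 and C3′ trans to the C2 aryl group; ring opening by β-elimination of O1 would be the reverse of a 5-endo-trig closure and should stay slow.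

**Step 7**
Reactants: 14 cis-fused lactone
Product: 15 meso-(2R,3S,4R,5S)-{2,5-bis[3,4-bis(benzyloxy)phenyl]tetrahydrofuran-3,4-diyl}dimethanol
Conditions: LiAlH4, THF, 0 °C → rt; Rochelle salt work-up
Reagents that add atoms: none
Why: Standard LiAlH4 reduction of a γ-lactone to the 1,4-diol leaves the benzyl ethers and all four stereocentres untouched and restores the mirror plane, so both enantiomers of 14 give the same meso diol.

**Step 8**
Reactants: 15 meso diol
Product: 16 meso-(2R,3S,4R,5S)-{2,5-bis[3,4-bis(benzyloxy)phenyl]tetrahydrofuran-3,4-diyl}bis(methylene) diacetate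
Conditions: Ac2O, pyridine, DMAP (cat.), CH2Cl2, 0 °C → rt
Reagents that add atoms: acetic anhydride CC(=O)OC(C)=O
Why: DMAP-catalysed acylation of two unhindered primary alcohols under basic conditions avoids the acid that could ionise the benzylic ring carbons or divert the diol to a furofuran.

**Step 9**
Reactants: 16 tetrabenzyl diacetate
Product: 17 target CNP0416169.1, meso-(2R,3S,4R,5S)-[2,5-bis(3,4-dihydroxyphenyl)tetrahydrofuran-3,4-diyl]bis(methylene) diacetate
Conditions: H2 (1 atm), 10% Pd/C, EtOAc, rt; filtration under Ar
Reagents that add atoms: none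
Why: Under neutral conditions at atmospheric pressure, heterogeneous hydrogenolysis cleaves aryl benzyl ethers much faster than the ring benzylic C–O bonds, as is usual in the last step of 2,5-diaryltetrahydrofuran lignan syntheses, and it touches neither the acetates nor any stereocentre.

**Compound list**

1 | tetrahydrothiophene | C1CCSC1 | starting material
2 | allyl bromide | C=CCBr | starting material
3 | 1-allyltetrahydrothiophenium bromide | C=CC[S+]1CCCC1.[Br-] | intermediate
4 | 3,4-bis(benzyloxy)benzaldehyde | O=Cc1ccc(OCc2ccccc2)c(OCc2ccccc2)c1 | starting material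
5 | tetrahydrothiophenium allylide | C=C[CH-][S+]1CCCC1 | intermediate
6 | (±)-trans-2-[3,4-bis(benzyloxy)phenyl]-3-vinyloxirane | C=C[C@H]1O[C@@H]1c2ccc(OCc3ccccc3)c(OCc3ccccc3)c2 | intermediate
7 | Meldrum's acid (2,2-dimethyl-1,3-dioxane-4,6-dione) | CC1(C)OC(=O)CC(=O)O1 | starting material
8 | 5-[3,4-bis(benzyloxy)benzylidene]-2,2-dimethyl-1,3-dioxane-4,6-dione | CC1(C)OC(=O)C(=Cc2ccc(OCc3ccccc3)c(OCc3ccccc3)c2)C(=O)O1 | intermediate
9 | (±)-spiro-Meldrum tetrahydrofuran, 2,5-cis-diaryl, 4-vinyl trans to the C5 aryl | CC6(C)OC(=O)C1(C(=O)O6)[C@H](C=C)[C@@H](c2ccc(OCc3ccccc3)c(OCc3ccccc3)c2)O[C@H]1c2ccc(OCc3ccccc3)c(OCc3ccccc3)c2 | intermediate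
10 | secondary ozonide of 9 (C4 bears a 1,2,4-trioxolan-3-yl group, trioxolane carbon unassigned) | CC6(C)OC(=O)C1(C(=O)O6)[C@H](C7OCOO7)[C@@H](c2ccc(OCc3ccccc3)c(OCc3ccccc3)c2)O[C@H]1c2ccc(OCc3ccccc3)c(OCc3ccccc3)c2 | intermediate
11 | C4-formyl analogue of 9 | CC6(C)OC(=O)C1(C(=O)O6)[C@H](C=O)[C@@H](c2ccc(OCc3ccccc3)c(OCc3ccccc3)c2)O[C@H]1c2ccc(OCc3ccccc3)c(OCc3ccccc3)c2 | intermediate
12 | C4-hydroxymethyl analogue of 9 | CC6(C)OC(=O)C1(C(=O)O6)[C@H](CO)[C@@H](c2ccc(OCc3ccccc3)c(OCc3ccccc3)c2)O[C@H]1c2ccc(OCc3ccccc3)c(OCc3ccccc3)c2 | intermediate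
13 | (±)-cis-fused lactone acid, CO2H on C3 cis to the C2 aryl, both aryls exo | OC(=O)[C@@]12C(=O)OC[C@@H]1[C@@H](c3ccc(OCc4ccccc4)c(OCc4ccccc4)c3)O[C@H]2c3ccc(OCc4ccccc4)c(OCc4ccccc4)c3 | intermediate
14 | (±)-cis-fused 4,6-diaryltetrahydrofuro[3,4-c]furan-1-one, both aryls exo | O=C1OC[C@@H]2[C@@H](c3ccc(OCc4ccccc4)c(OCc4ccccc4)c3)O[C@@H](c3ccc(OCc4ccccc4)c(OCc4ccccc4)c3)[C@H]12 | intermediate
15 | meso-(2R,3S,4R,5S) tetrabenzyl diol | OC[C@@H]1[C@H](CO)[C@@H](c2ccc(OCc3ccccc3)c(OCc3ccccc3)c2)O[C@H]1c2ccc(OCc3ccccc3)c(OCc3ccccc3)c2 | intermediate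
16 | meso-(2R,3S,4R,5S) tetrabenzyl diacetate | CC(=O)OC[C@@H]1[C@H](COC(C)=O)[C@@H](c2ccc(OCc3ccccc3)c(OCc3ccccc3)c2)O[C@H]1c2ccc(OCc3ccccc3)c(OCc3ccccc3)c2 | intermediate
17 | CNP0416169.1 | CC(=O)OC[C@@H]1[C@H](COC(C)=O)[C@@H](c2ccc(O)c(O)c2)O[C@H]1c1ccc(O)c(O)c1 | target

**Step count**

Total steps: 9. Longest linear sequence: 8 (steps 1, 2, 4, 5, 6, 7, 8, 9). Step 3 is the convergent branch.

**Steps most likely to fail**

**Step 4.**
- **What may go wrong:** the strained, p-alkoxy-activated oxirane may rearrange by hydride shift within the zwitterion. It may also oligomerise through alkoxide attack on a second allyl unit. Either could be faster than capture of the hindered benzylic alkoxide by 8.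
- **Fallback:** it sets out from 4, uses 8, and comes back at 9. It replaces strain-release ionisation by the known cascade of a hydroxy-substituted open-chain allylic carbonate with an activated alkene.
- **Route:** aldehyde 4 is added to dilithiated propargyl alcohol (n-BuLi, THF, −78 °C) to give (±)-1-[3,4-bis(benzyloxy)phenyl]but-2-yne-1,4-diol F1. Alkoxide-directed trans-hydroalumination (LiAlH4, THF) should give (±)-(E)-1-[3,4-bis(benzyloxy)phenyl]but-2-ene-1,4-diol F2. Methyl chloroformate and pyridine at −20 °C acylate the primary hydroxyl only, giving (±)-(E)-4-[3,4-bis(benzyloxy)phenyl]-4-hydroxybut-2-en-1-yl methyl carbonate F3.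
- **Return:** with Pd2(dba)3/dppe in THF, F3 ionises at the primary terminus, and the released methoxide deprotonates the benzylic alcohol. Oxa-Michael addition to 8 and 5-exo closure then deliver 9. Here the 4,5-trans relation is set only by the preference of the closure to keep the C5 aryl group away from the allyl–palladium fragment.

**Step 2.**
- **What may go wrong:** betaine formation from the weakly stabilised allylide may be too irreversible, giving poor trans/cis selectivity. Acid-triggered opening of the oxirane during the separation would add to the loss.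
- **Fallback:** it sets out from 4 and 1 and comes back at 6. It reverses the polarity of the epoxide disconnection, so that a benzylic ylide meets an enal, a pairing that generally closes with higher trans preference.
- **Route:** NaBH4 in MeOH reduces 4 to 3,4-bis(benzyloxy)benzyl alcohol F4. Treatment with tetrahydrothiophene 1 and HBF4·OEt2 in CH2Cl2 at 0 °C gives 1-[3,4-bis(benzyloxy)benzyl]tetrahydrothiophenium tetrafluoroborate F5.
- **Return:** powdered KOH in MeCN at −10 °C generates the tetrahydrothiophenium 3,4-bis(benzyloxy)benzylide F6. This adds 1,2 to slowly introduced acrolein and closes to 6.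

**Step 5.**
- **What may go wrong:** ozone may over-oxidise the catechol ether rings or the benzylic CH2 groups. The Meldrum ring may also undergo solvolysis before the lactone can form.
- **Fallback:** it sets out from 9 and comes back at 14. It dismantles the Meldrum ring first, so that an osmium-based cleavage becomes safe, because a plain methyl ester does not acylate the transient diol at a competitive rate.
- **Route:** NaOMe in MeOH at rt opens 9 to 2,5-diaryl-3-(methoxycarbonyl)-4-vinyltetrahydrofuran-3-carboxylic acid F7. Heating in DMSO at 120 °C decarboxylates it to methyl 2,5-diaryl-4-vinyltetrahydrofuran-3-carboxylate F8, as C3 epimers. Lemieux–Johnson cleavage (OsO4 cat., NaIO4, 2,6-lutidine, dioxane–H2O) gives methyl 2,5-diaryl-4-formyltetrahydrofuran-3-carboxylate F9. NaBH4 in MeOH gives methyl 2,5-diaryl-4-(hydroxymethyl)tetrahydrofuran-3-carboxylate F10.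
- **Return:** catalytic NaOMe then equilibrates C3. Only the epimer with the ester cis to C4′ can lactonise, so both epimers should drain into 14.

**Further compounds**

F1 | step 4 | (±)-1-[3,4-bis(benzyloxy)phenyl]but-2-yne-1,4-diol | OCC#C[C@H](O)c1ccc(OCc2ccccc2)c(OCc2ccccc2)c1
F2 | step 4 | (±)-(E)-1-[3,4-bis(benzyloxy)phenyl]but-2-ene-1,4-diol | OC/C=C/[C@H](O)c1ccc(OCc2ccccc2)c(OCc2ccccc2)c1
F3 | step 4 | (±)-(E)-4-[3,4-bis(benzyloxy)phenyl]-4-hydroxybut-2-en-1-yl methyl carbonate | COC(=O)OC/C=C/[C@H](O)c1ccc(OCc2ccccc2)c(OCc2ccccc2)c1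
F4 | step 2 | 3,4-bis(benzyloxy)benzyl alcohol | OCc1ccc(OCc2ccccc2)c(OCc2ccccc2)c1
F5 | step 2 | 1-[3,4-bis(benzyloxy)benzyl]tetrahydrothiophenium tetrafluoroborate | F[B-](F)(F)F.C(c1ccc(OCc2ccccc2)c(OCc2ccccc2)c1)[S+]1CCCC1
F6 | step 2 | tetrahydrothiophenium 3,4-bis(benzyloxy)benzylide | [CH-](c1ccc(OCc2ccccc2)c(OCc2ccccc2)c1)[S+]1CCCC1
F7 | step 5 | 2,5-bis[3,4-bis(benzyloxy)phenyl]-3-(methoxycarbonyl)-4-vinyltetrahydrofuran-3-carboxylic acid (C3 unassigned) | COC(=O)C1(C(=O)O)[C@H](C=C)[C@@H](c2ccc(OCc3ccccc3)c(OCc3ccccc3)c2)O[C@H]1c2ccc(OCc3ccccc3)c(OCc3ccccc3)c2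
F8 | step 5 | methyl 2,5-bis[3,4-bis(benzyloxy)phenyl]-4-vinyltetrahydrofuran-3-carboxylate (C3 epimers) | COC(=O)C1[C@H](C=C)[C@@H](c2ccc(OCc3ccccc3)c(OCc3ccccc3)c2)O[C@H]1c2ccc(OCc3ccccc3)c(OCc3ccccc3)c2
F9 | step 5 | methyl 2,5-bis[3,4-bis(benzyloxy)phenyl]-4-formyltetrahydrofuran-3-carboxylate (C3 epimers) | COC(=O)C1[C@H](C=O)[C@@H](c2ccc(OCc3ccccc3)c(OCc3ccccc3)c2)O[C@H]1c2ccc(OCc3ccccc3)c(OCc3ccccc3)c2
F10 | step 5 | methyl 2,5-bis[3,4-bis(benzyloxy)phenyl]-4-(hydroxymethyl)tetrahydrofuran-3-carboxylate (C3 epimers) | COC(=O)C1[C@H](CO)[C@@H](c2ccc(OCc3ccccc3)c(OCc3ccccc3)c2)O[C@H]1c2ccc(OCc3ccccc3)c(OCc3ccccc3)c2
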